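Remark on the chemistry: the ansa chain is numbered C1 (amide carbonyl) to C15 (benzylic carbon) and the arene C16–C21 (C18 phenol, C20 nitrogen). The target is read as (6S,7R,10S,11R,12S,14R) with E alkenes at C2=C3 and C8=C9. (+)-Ipc2BOMe means the B-methoxydiisopinocampheylborane made from (−)-α-pinene, whose oxidation returns (1S,2S,3S,5R)-isopinocampheol. Both enantiomers of 4-benzyl-3-propionyloxazolidin-2-one and 2-(triphenylphosphoranylidene)propanal are taken as purchased materials.

## Analysis of the target

The target 44 is a 19-membered ansa-macrolactam. A fifteen-carbon chain (C1 to C15) bridges the meta positions C20 (nitrogen) and C16 of a benzene ring (C16–C21) that carries a free phenol at C18. The chain holds six stereocentres in two groups separated by the E-trisubstituted C8=C9 alkene. The C6 methyl and C7 carbamate are syn; the C10 methyl and C11 hydroxyl are syn, the C11 hydroxyl and C12 methoxy are anti, and C12 and C14 are 1,3-anti across the C13 methylene. A second E-trisubstituted alkene, C2=C3, is conjugated to the anilide. The sensitive groups are the primary carbamate on the allylic C7 (ionisable, base-labile, able to migrate to a free C11 hydroxyl), the oxidation-prone 3-amino-5-hydroxyphenyl ring, and the enamide acceptor. The synthesis is hard because a flexible 19-membered ring must be closed without disturbing these groups, and because C8=C9 and C13H2 insulate the stereo-groups from each other, so the C6/C7 pair, the C10–C12 triad and C14 must each be set by reagent control. The strategy rests on the C4–C5 ethylene: it links the sp2 carbon C3 of the enamide to C6, a methyl-bearing stereocentre next to the C7 carbinol, so C4–C5 is the hydroborated form of the vinyl group that a crotylation of a C7 aldehyde leaves on C6.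

## Retrosynthetic reasoning

**Silyl ethers (44 to 43).** The last operation is kept trivial: 44 is traced back to 43, with C11 as a TBS ether and the phenol as a TIPS ether. This keeps the aminophenol and the C11 hydroxyl masked until nothing else has to be done, and both groups fall to fluoride in one step. The phenol gets the bulkier silyl group because, until the nitrogen is acylated, it sits on an electron-poor nitroarene from which a smaller aryl silyl ether would be lost under hydride, peroxide, borate or aqueous carbonate conditions. C11 is kept as TBS because that ether must finally leave a crowded site.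

**C3–C4 (43 to 41 through 42).** The ring is opened between the enamide carbon C3 and the methylene C4. This gives the (E)-β-iodoenamide 41 with a vinyl group on C6; the alkylborane 42 is the species that actually cyclises. The cut is made here for three reasons. The vinyl group is what the crotylation that sets C6 and C7 leaves behind, so the coupling handle costs nothing. No stereocentre is made or endangered in the ring closure, and the E geometry of C2=C3 is fixed beforehand in a three-carbon reagent. The amide bond can then be made early and between two molecules. Cutting at N–C1 or N–C20 would ask a weakly nucleophilic aniline or a metal-mediated arylation to close the ring, and cutting at C8=C9 would mean building a trisubstituted alkene inside the ring. The forward step must hydroborate one alkene out of three and couple within the molecule, not between molecules.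

**N–C1 (41 to 35 and 39).** The anilide bond is cut to aniline 35 and (E)-3-iodo-2-methylacrylic acid 39, used as its chloride 40. The acylation only has to distinguish an aniline from a primary carbamate nitrogen. Acid 39 goes back to the diiodomethyl malonate 38 and to diethyl methylmalonate 36 (through its enolate 37). C3 comes from a one-carbon electrophile, and a decarboxylative elimination sets the E geometry.

**Nitrogen and carbamate (35 to 34 to 32).** The aniline is carried as a nitro group (34) from the first step, so no nitrogen protecting group is needed. The carbamate is put on the C7 hydroxyl of 32 as soon as that hydroxyl exists (through 33), so C7 never needs a protecting group either.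

**C6–C7 (32 to 28 and 29).** The C6–C7 bond is cut to the C7 enal 28 and a (Z)-crotyl unit from cis-but-2-ene 29, delivered by the chiral borane 31 (made through 30). One step then gives the syn C6/C7 pair, the absolute configuration and the terminal alkene for the key step. This is the only place where the crotyl reagent, which has to be made fresh at low temperature, is used.

**C8=C9 (28 to 26 and 27).** The enal is cut at its double bond to aldehyde 26 and the stabilised formyl ylide 27. The ylide is not basic, so the C10 centre next to the aldehyde is not put at risk, and a stabilised ylide gives the E alkene. Aldehyde 26 is the oxidised form of alcohol 25, which comes from the silylated imide 24 by reductive removal of the auxiliary.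

**C10–C11 (24 to 23 to 20 and 21).** The C10/C11 syn pair is cut as an aldol between the α-methoxy aldehyde 20 and the boron enolate 22 of the propionyl imide 21. The aldol leaves C9 as a carbonyl carbon, which is turned into the C8=C9 alkene by olefination without any alkene metathesis on a hindered, allylically branched chain. The auxiliary sets 10R,11R, and the required 11,12-anti relation is the one a (Z)-enolate prefers with an α-alkoxy aldehyde, so reagent and substrate agree. A second crotylation followed by cross-metathesis would be two steps shorter and is kept as the reserve for this sequence.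

**C12–O (20 to 19 to 18 to 17 to 15).** The C12 methoxy group is traced to a hydroxyl introduced on the enolate 16 of the acyl oxazolidinone 15. The auxiliary sets C12 without help from the remote C14 centre.

**C12–C13 (15 to 14 to 9 and 13).** The two carbons C11 and C12 and the auxiliary are added together by olefination of aldehyde 9 with phosphonate 13, followed by saturation of the alkene. Phosphonate 13 comes from 10 and 11 through 12.

**C14–C15 (9 to 8 to 7 to 5 and 4).** C14 is set by alkylating the enolate 6 of (S)-4-benzyl-3-propionyloxazolidin-2-one 5 with the benzylic bromide 4, a reactive electrophile of the kind this alkylation needs.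

**Arene (4 to 3 to 2 to 1).** Bromide 4 comes from 3-hydroxy-5-nitrobenzoic acid 1 by reduction, phenol silylation and bromination. The substitution pattern of the target arene is bought, not made.

## Alternatives that were turned down

**Alternative 1:** Two arene bonds, C18–C19 and C20–C21, are cut, so that the benzene ring and the macrolactam form in one step. The open chain would end in a 3-substituted cyclobutenone (C16, C17, C18, C21) and an N-alkynyl amide (C19, C20).
- Forward key step: heating at high dilution opens the cyclobutenone to a vinylketene, which adds to the ynamide; a second ring opening and a 6π closure give the phenol A1 (N-4-methoxybenzyl lactam, C7 O-TES, C11 O-TBS).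
- For it: two rings and two C–C bonds form in one metal-free step, the phenol appears unprotected, and no nitro group has to be carried through the chain synthesis. On convergence and bonds formed per step it is stronger than the chosen route.
- Against it: the ketene–ynamide cycloaddition must find its partner across a 19-membered ring, while vinylketenes dimerise readily. The ynamide nitrogen carries the C1 enoyl group, a hydration-prone unit that must be assembled on a full-length chain. After the key step A1 still needs N-debenzylation (oxidative conditions threaten the aminophenol, acidic ones the allylic C7 oxygen), TES removal, carbamoylation and desilylation: four steps against one.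
- Comparison: the chosen route gives up that elegance for a ring closure of a well-charted reaction class and an end game of one step.

**Alternative 2:** The ring is cut at C8–C9 as an alkyne, and the trisubstituted alkene is made afterwards.
- Forward key step: ring-closing alkyne metathesis of a diyne with methyl-capped alkynes on C7 and C10, using a molybdenum alkylidyne of the type Mo(≡CAr)(OSiPh3)3 over molecular sieves, gives cycloalkyne A2 with loss of a volatile small alkyne. A hydroxyl-directed trans-hydrostannation and a methyl-for-tin exchange would then create C8(Me)=C9.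
- For it: alkyne metathesis is indifferent to ring size, tolerates the anilide, is driven by loss of a volatile by-product and runs at higher concentration than a cross-coupling macrocyclisation. On the reliability of the ring closure itself it is the stronger option.
- Against it: neither the alkene geometry nor the C8 methyl exists at ring closure; both must come from a regio- and stereoselective hydrometalation between two stereocentres. The directing C7 hydroxyl must first be freed, so five steps follow the ring closure (desilylation, hydrostannation, methylation, carbamoylation, final desilylation), one with stoichiometric tin. The propargylic centres C7 and C10 cannot be made by the aldol and crotylation logic used here.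
- Comparison: the chosen route has both alkenes in place before cyclisation and needs one step after it.

**Alternative 3:** The aryl–nitrogen bond N–C20 is cut.
- Forward key step: intramolecular Goldberg-type amidation of an aryl bromide by the primary C1 enamide, with CuI, a 1,2-diamine ligand and K3PO4 in a hot ethereal solvent, gives lactam A3 (C7 O-TES, C11 O-TBS, phenol O-TIPS).
- For it: no nitro group is needed, and an aryl bromide is inert to the hydrides, enolates and organometallics of a long chain synthesis. In this respect it is stronger than the chosen route, whose nitro group restricts reductants and excludes hard organometallics.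
- Against it: the amidate must bind copper and then meet the aryl bromide of the same molecule at high dilution, where catalysis by CuI is slow and usually needs much metal and temperatures above 100 °C. A primary carbamate on an allylic carbon is unlikely to survive hot phosphate, so C7 must be carried as a TES ether and three steps follow the ring closure. The E-enamide can isomerise or add nucleophiles at that temperature.
- Comparison: the chosen route closes the ring near 45 °C with the carbamate already in place, and makes the anilide between two molecules with an acid chloride.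

Key step: step 25

## Route

Step 1
Reactants: 1 3-hydroxy-5-nitrobenzoic acid
Product: 2 3-(hydroxymethyl)-5-nitrophenol
Conditions: BH3·THF, THF, 0 °C → rt; then H2O
Reagents that add atoms: none
Why: Chemoselective borane reduction of a carboxylic acid: the acyloxyborane is reduced much faster than an aromatic nitro group, so the benzylic alcohol forms with the nitrogen untouched.

Step 2
Reactants: 2 3-(hydroxymethyl)-5-nitrophenol
Product: 3 [3-nitro-5-(triisopropylsilyloxy)phenyl]methanol
Conditions: TIPSCl (1.05 equiv), Et3N, CH2Cl2, 0 °C → rt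
Reagents that add atoms: triisopropylsilyl chloride, CC(C)[Si](Cl)(C(C)C)C(C)C
Why: Chemoselective O-silylation: Et3N deprotonates only the acidic nitrophenol, and the phenoxide is silylated while the neutral primary alcohol is inert to the hindered chloride without a nucleophilic catalyst.

Step 3
Reactants: 3 [3-nitro-5-(triisopropylsilyloxy)phenyl]methanol
Product: 4 3-nitro-5-(triisopropylsilyloxy)benzyl bromide
Conditions: CBr4, PPh3, CH2Cl2, 0 °C
Reagents that add atoms: carbon tetrabromide, BrC(Br)(Br)Br
Why: Appel bromination of a primary benzylic alcohol under neutral conditions, which leaves the aryl silyl ether and the nitro group alone.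

Step 4
Reactants: 5 (S)-4-benzyl-3-propionyloxazolidin-2-one; 4 3-nitro-5-(triisopropylsilyloxy)benzyl bromide
Product: 7 (S)-4-benzyl-3-[(R)-2-methyl-3-[3-nitro-5-(triisopropylsilyloxy)phenyl]propanoyl]oxazolidin-2-one, via sodium (Z)-enolate of the propionyl imide 6 (not isolated)
Conditions: NaN(SiMe3)2, THF, −78 °C; then 4, −78 → −30 °C
Reagents that add atoms: none
Why: Evans asymmetric alkylation: the chelated (Z)-enolate 6 is shielded on one face by the benzyl group of the auxiliary, so the benzylic bromide enters from the open face and sets C14 as R.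

Step 5
Reactants: 7 (S)-4-benzyl-3-[(R)-2-methyl-3-[3-nitro-5-(triisopropylsilyloxy)phenyl]propanoyl]oxazolidin-2-one
Product: 8 (R)-2-methyl-3-[3-nitro-5-(triisopropylsilyloxy)phenyl]propan-1-ol
Conditions: LiBH4, H2O (1 equiv), Et2O, 0 °C
Reagents that add atoms: none
Why: Reductive removal of the auxiliary: borohydride attacks the exocyclic imide carbonyl and gives the primary alcohol; the nitro group and the aryl silyl ether are inert to LiBH4 and C14 cannot epimerise.

Step 6
Reactants: 8 (R)-2-methyl-3-[3-nitro-5-(triisopropylsilyloxy)phenyl]propan-1-ol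
Product: 9 (R)-2-methyl-3-[3-nitro-5-(triisopropylsilyloxy)phenyl]propanal
Conditions: Dess–Martin periodinane, NaHCO3, CH2Cl2, 0 °C → rt; used at once
Reagents that add atoms: none
Why: Dess–Martin oxidation under buffered, non-basic conditions; the α-methyl aldehyde is not stored, which limits epimerisation at C14.

Step 7
Reactants: 10 2-(diethoxyphosphoryl)acetic acid; 11 (S)-4-benzyloxazolidin-2-one
Product: 13 (S)-4-benzyl-3-[2-(diethoxyphosphoryl)acetyl]oxazolidin-2-one, via pivalic mixed anhydride of the phosphonoacetic acid 12 (not isolated)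
Conditions: PivCl, Et3N, THF, −20 °C; then 11, LiCl, rt
Reagents that add atoms: none
Why: N-acylation of an oxazolidinone through a mixed pivalic anhydride: LiCl acidifies the carbamate N–H so that Et3N suffices, and the hindered pivaloyl carbonyl of 12 is not attacked.

Step 8
Reactants: 9 (R)-2-methyl-3-[3-nitro-5-(triisopropylsilyloxy)phenyl]propanal; 13 (S)-4-benzyl-3-[2-(diethoxyphosphoryl)acetyl]oxazolidin-2-one
Product: 14 (S)-4-benzyl-3-[(2E,4R)-4-methyl-5-[3-nitro-5-(triisopropylsilyloxy)phenyl]pent-2-enoyl]oxazolidin-2-one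
Conditions: LiCl, iPr2NEt, MeCN, rt
Reagents that add atoms: none
Why: Horner–Wadsworth–Emmons olefination under Masamune–Roush conditions: lithium chelation lets an amine base deprotonate the phosphonate, which spares the epimerisable aldehyde, and the stabilised phosphonate gives the E enoyl imide. The step adds C11, C12 and the auxiliary that will control C12.

Step 9
Reactants: 14 (S)-4-benzyl-3-[(2E,4R)-4-methyl-5-[3-nitro-5-(triisopropylsilyloxy)phenyl]pent-2-enoyl]oxazolidin-2-one
Product: 15 (S)-4-benzyl-3-[(S)-4-methyl-5-[3-nitro-5-(triisopropylsilyloxy)phenyl]pentanoyl]oxazolidin-2-one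
Conditions: H2 (1 atm), RhCl(PPh3)3 (10 mol %), benzene/EtOH, rt
Reagents that add atoms: none
Why: Homogeneous hydrogenation with RhCl(PPh3)3 reduces the disubstituted conjugated alkene and leaves the aromatic nitro group, which H2 over Pd/C or PtO2 would reduce. The C14 descriptor changes from R to S only because the ranking of its neighbours changes.

Step 10
Reactants: 15 (S)-4-benzyl-3-[(S)-4-methyl-5-[3-nitro-5-(triisopropylsilyloxy)phenyl]pentanoyl]oxazolidin-2-one
Product: 17 (S)-4-benzyl-3-[(2S,4R)-2-hydroxy-4-methyl-5-[3-nitro-5-(triisopropylsilyloxy)phenyl]pentanoyl]oxazolidin-2-one, via sodium (Z)-enolate of the pentanoyl imide 16 (not isolated)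
Conditions: NaN(SiMe3)2, THF, −78 °C; 2-(phenylsulfonyl)-3-phenyloxaziridine, −78 °C; AcOH quench
Reagents that add atoms: 2-(phenylsulfonyl)-3-phenyloxaziridine (Davis oxaziridine), O=S(=O)(c1ccccc1)N1OC1c1ccccc1
Why: Electrophilic enolate hydroxylation with the Davis oxaziridine: the chelated (Z)-enolate 16 takes the oxygen on the face away from the benzyl group, the same facial sense as in step 4, which gives 12S. The distant C14 centre has no influence.

Step 11
Reactants: 17 (S)-4-benzyl-3-[(2S,4R)-2-hydroxy-4-methyl-5-[3-nitro-5-(triisopropylsilyloxy)phenyl]pentanoyl]oxazolidin-2-one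
Product: 18 (S)-4-benzyl-3-[(2S,4R)-2-methoxy-4-methyl-5-[3-nitro-5-(triisopropylsilyloxy)phenyl]pentanoyl]oxazolidin-2-one
Conditions: Me3OBF4, 1,8-bis(dimethylamino)naphthalene, 4 Å MS, CH2Cl2, 0 °C → rt
Reagents that add atoms: trimethyloxonium tetrafluoroborate, C[O+](C)C.F[B-](F)(F)F
Why: O-methylation with Me3OBF4 buffered by a non-nucleophilic amine: no alkoxide forms, so neither epimerisation at C12 nor attack of the hydroxyl on the oxazolidinone carbonyl can compete.

Step 12
Reactants: 18 (S)-4-benzyl-3-[(2S,4R)-2-methoxy-4-methyl-5-[3-nitro-5-(triisopropylsilyloxy)phenyl]pentanoyl]oxazolidin-2-one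
Product: 19 (2S,4R)-2-methoxy-4-methyl-5-[3-nitro-5-(triisopropylsilyloxy)phenyl]pentan-1-ol
Conditions: LiBH4, MeOH (1 equiv), THF, 0 °C
Reagents that add atoms: none
Why: Reductive cleavage of the imide as in step 5; C12 is safe because no enolisable carbonyl survives.

Step 13
Reactants: 19 (2S,4R)-2-methoxy-4-methyl-5-[3-nitro-5-(triisopropylsilyloxy)phenyl]pentan-1-ol
Product: 20 (2S,4R)-2-methoxy-4-methyl-5-[3-nitro-5-(triisopropylsilyloxy)phenyl]pentanal
Conditions: Dess–Martin periodinane, NaHCO3, CH2Cl2, 0 °C; used crude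
Reagents that add atoms: none
Why: Buffered Dess–Martin oxidation; the α-methoxy aldehyde is carried on cold and crude to avoid hydration and epimerisation at C12.

Step 14
Reactants: 20 (2S,4R)-2-methoxy-4-methyl-5-[3-nitro-5-(triisopropylsilyloxy)phenyl]pentanal; 21 (R)-4-benzyl-3-propionyloxazolidin-2-one
Product: 23 (R)-4-benzyl-3-[(2R,3R,4S,6R)-3-hydroxy-4-methoxy-2,6-dimethyl-7-[3-nitro-5-(triisopropylsilyloxy)phenyl]heptanoyl]oxazolidin-2-one, via dibutylboron (Z)-enolate of the propionyl imide 22 (not isolated)
Conditions: 21, Bu2BOTf, iPr2NEt, CH2Cl2, −78 → 0 °C; then 20, −78 → 0 °C; pH 7 buffer, MeOH, H2O2, 0 °C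
Reagents that add atoms: none
Why: Evans syn aldol reaction: the (Z)-boron enolate 22 reacts through a closed chair transition state in which the R auxiliary, with its carbonyl dipoles opposed, exposes the enolate face that gives the C10/C11 syn pair as 10R,11R. A (Z)-enolate adds to an α-alkoxy aldehyde with 11,12-anti preference (Cornforth-type transition state), so auxiliary and aldehyde are matched.

Step 15
Reactants: 23 (R)-4-benzyl-3-[(2R,3R,4S,6R)-3-hydroxy-4-methoxy-2,6-dimethyl-7-[3-nitro-5-(triisopropylsilyloxy)phenyl]heptanoyl]oxazolidin-2-one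
Product: 24 (R)-4-benzyl-3-[(2R,3R,4S,6R)-3-(tert-butyldimethylsilyloxy)-4-methoxy-2,6-dimethyl-7-[3-nitro-5-(triisopropylsilyloxy)phenyl]heptanoyl]oxazolidin-2-one
Conditions: TBSOTf, 2,6-lutidine, CH2Cl2, −78 → 0 °C
Reagents that add atoms: tert-butyldimethylsilyl triflate, CC(C)(C)[Si](C)(C)OS(=O)(=O)C(F)(F)F
Why: Silylation of a hindered secondary alcohol with a silyl triflate and a hindered pyridine base; capping the aldol hydroxyl also blocks retro-aldol cleavage, and this C11 ether stays until the last step.

Step 16
Reactants: 24 (R)-4-benzyl-3-[(2R,3R,4S,6R)-3-(tert-butyldimethylsilyloxy)-4-methoxy-2,6-dimethyl-7-[3-nitro-5-(triisopropylsilyloxy)phenyl]heptanoyl]oxazolidin-2-one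
Product: 25 (2S,3R,4S,6R)-3-(tert-butyldimethylsilyloxy)-4-methoxy-2,6-dimethyl-7-[3-nitro-5-(triisopropylsilyloxy)phenyl]heptan-1-ol
Conditions: LiBH4, MeOH (1 equiv), THF, 0 °C
Reagents that add atoms: none
Why: Reductive removal of the auxiliary as in step 5: the exocyclic imide carbonyl is reduced to the primary alcohol, while the nitro group and both silyl ethers are inert to LiBH4. The C10 descriptor changes from R to S only because the ranking of its neighbours changes.

Step 17
Reactants: 25 (2S,3R,4S,6R)-3-(tert-butyldimethylsilyloxy)-4-methoxy-2,6-dimethyl-7-[3-nitro-5-(triisopropylsilyloxy)phenyl]heptan-1-ol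
Product: 26 (2R,3R,4S,6R)-3-(tert-butyldimethylsilyloxy)-4-methoxy-2,6-dimethyl-7-[3-nitro-5-(triisopropylsilyloxy)phenyl]heptanal
Conditions: Dess–Martin periodinane, NaHCO3, CH2Cl2, 0 °C → rt; used at once
Reagents that add atoms: none
Why: Buffered Dess–Martin oxidation of a primary alcohol; the α-methyl-β-silyloxy aldehyde is used without storage, so neither epimerisation at C10 nor β-elimination of the silyloxy group has time to occur.

Step 18
Reactants: 26 (2R,3R,4S,6R)-3-(tert-butyldimethylsilyloxy)-4-methoxy-2,6-dimethyl-7-[3-nitro-5-(triisopropylsilyloxy)phenyl]heptanal; 27 2-(triphenylphosphoranylidene)propanal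
Product: 28 (2E,4S,5R,6S,8R)-5-(tert-butyldimethylsilyloxy)-6-methoxy-2,4,8-trimethyl-9-[3-nitro-5-(triisopropylsilyloxy)phenyl]non-2-enal
Conditions: 27 (2 equiv), toluene, 90 °C
Reagents that add atoms: none
Why: Wittig olefination with a stabilised formyl ylide: the reversible addition of such ylides leads to the E-trisubstituted enal, and the ylide is not basic enough to epimerise C10. The conjugated, α-branched enal formed is much less electrophilic than 26, so a second homologation does not compete.

Step 19
Reactants: 28 (2E,4S,5R,6S,8R)-5-(tert-butyldimethylsilyloxy)-6-methoxy-2,4,8-trimethyl-9-[3-nitro-5-(triisopropylsilyloxy)phenyl]non-2-enal; 29 cis-but-2-ene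
Product: 32 (3S,4R,5E,7S,8R,9S,11R)-8-(tert-butyldimethylsilyloxy)-9-methoxy-3,5,7,11-tetramethyl-12-[3-nitro-5-(triisopropylsilyloxy)phenyl]dodeca-1,5-dien-4-ol, via (Z)-crotylpotassium 30 (not isolated), via (Z)-crotyldiisopinocampheylborane 31 (not isolated)
Conditions: 29 (excess), n-BuLi, KOtBu, THF, −78 → −45 °C; (+)-Ipc2BOMe (slight excess over n-BuLi), −78 °C; BF3·OEt2; then 28, −78 °C; NaBO3·4H2O, H2O, rt
Reagents that add atoms: none
Why: Brown (Z)-crotylboration: the aldehyde reacts through a closed chair transition state with the Z-methyl axial, which gives the C6/C7 syn pair, and the isopinocampheyl groups of the (−)-α-pinene series select the aldehyde face that gives 7R, the nearest stereocentre (C10) being too remote to compete. An allylborane adds to an enal only in the 1,2 sense, all organoalkali is consumed by the borinate before 28 is added so the nitroarene never meets it, and the vinyl group left on C6 is the handle for the ring closure.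

Step 20
Reactants: 32 (3S,4R,5E,7S,8R,9S,11R)-8-(tert-butyldimethylsilyloxy)-9-methoxy-3,5,7,11-tetramethyl-12-[3-nitro-5-(triisopropylsilyloxy)phenyl]dodeca-1,5-dien-4-ol
Product: 34 (3S,4R,5E,7S,8R,9S,11R)-8-(tert-butyldimethylsilyloxy)-9-methoxy-3,5,7,11-tetramethyl-12-[3-nitro-5-(triisopropylsilyloxy)phenyl]dodeca-1,5-dien-4-yl carbamate, via N-(trichloroacetyl)carbamate of the C7 alcohol 33 (not isolated)
Conditions: Cl3CC(O)NCO, CH2Cl2, 0 °C; then neutral Al2O3, rt
Reagents that add atoms: trichloroacetyl isocyanate, O=C=NC(=O)C(Cl)(Cl)Cl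
Why: Carbamoylation of a secondary alcohol with an acyl isocyanate, then hydrolytic loss of the trichloroacetyl group on neutral Al2O3; the neutral second stage spares the aryl silyl ether on the nitroarene.

Step 21
Reactants: 34 nitroarene carbamate
Product: 35 (3S,4R,5E,7S,8R,9S,11R)-12-[3-amino-5-(triisopropylsilyloxy)phenyl]-8-(tert-butyldimethylsilyloxy)-9-methoxy-3,5,7,11-tetramethyldodeca-1,5-dien-4-yl carbamate
Conditions: Fe powder, NH4Cl, EtOH/H2O, 70 °C
Reagents that add atoms: none
Why: Béchamp-type reduction of an aromatic nitro group by Fe in weakly acidic aqueous ethanol; alkenes, the allylic carbamate and both silyl ethers are inert to it, unlike under catalytic hydrogenation.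

Step 22
Reactants: 36 diethyl methylmalonate
Product: 38 diethyl 2-(diiodomethyl)-2-methylmalonate, via sodium enolate of diethyl methylmalonate 37 (not isolated)
Conditions: NaH, Et2O, reflux; CHI3, reflux
Reagents that add atoms: iodoform, IC(I)I
Why: C-alkylation of the malonate enolate 37 by iodoform (diiodocarbene formation, capture by the enolate, protonation); this installs the future C3 carrying two iodines.

Step 23
Reactants: 38 diethyl 2-(diiodomethyl)-2-methylmalonate
Product: 39 (E)-3-iodo-2-methylacrylic acid
Conditions: KOH, EtOH/H2O, reflux; then aq. HCl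
Reagents that add atoms: potassium hydroxide, [K+].[OH-]
Why: Saponification followed by decarboxylative elimination of iodide: loss of CO2 and iodide gives the alkene with iodine trans to the remaining carboxylate, that is the E acid.

Step 24
Reactants: 35 aniline carbamate; 39 (E)-3-iodo-2-methylacrylic acid
Product: 41 N-[3-[(2R,4S,5R,6S,7E,9R,10S)-5-(tert-butyldimethylsilyloxy)-9-(carbamoyloxy)-4-methoxy-2,6,8,10-tetramethyldodeca-7,11-dien-1-yl]-5-(triisopropylsilyloxy)phenyl]-(E)-3-iodo-2-methylacrylamide, via (E)-3-iodo-2-methylacryloyl chloride 40 (not isolated)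
Conditions: 39, (COCl)2, cat. DMF, CH2Cl2, 0 °C → rt, concentrate; then 35, pyridine, CH2Cl2, 0 °C
Reagents that add atoms: none
Why: Acid chloride formation and N-acylation of an aniline in the presence of pyridine; the aniline is far more nucleophilic than the primary carbamate nitrogen, and the alkenyl iodide geometry is not at risk.

Step 25
Reactants: 41 seco (E)-β-iodoenamide with the C6 vinyl group
Product: 43 macrolactam bis-silyl ether (skeleton of the target carrying C11 O-TBS plus phenol O-TIPS), via C4 B-alkyl-9-borabicyclo[3.3.1]nonane 42 (not isolated)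
Conditions: 9-BBN (3 equiv), THF, rt; then syringe-pump addition to Pd(dppf)Cl2 (20 mol %), AsPh3 (40 mol %), Cs2CO3, DMF/THF/H2O, 45 °C, about 1 mM
Reagents that add atoms: none
Why: B-alkyl Suzuki–Miyaura macrocyclisation. 9-BBN adds to the only monosubstituted alkene (C4=C5) with boron on C4; the trisubstituted C8=C9 alkene and the electron-poor, iodine-bearing C2=C3 alkene are too hindered to react at room temperature, and borane consumed by the carbamate and anilide N–H bonds is covered by the excess and released on aqueous work-up. Zerovalent palladium, formed from Pd(dppf)Cl2 in the flask, inserts into the C3–I bond with retention of the E geometry, the base-activated borate of 42 transfers its primary alkyl group to palladium, and reductive elimination forms C3–C4. The closest known reaction type is the coupling, between molecules and in macrocyclisations, of B-alkyl-9-BBN reagents with (E)-alkenyl iodides under Pd(dppf)Cl2/AsPh3/carbonate conditions. The 19-membered ring closes end to end through a large palladacycle in which the alkyl and alkenyl groups sit cis on palladium; small-ring closure rules do not apply, and ring closure is favoured over oligomerisation only by keeping the concentration of 42 low (slow addition, about 1 mM). No stereocentre is formed, and C6 is untouched because neither hydroboration nor transmetalation involves it. The wide bite angle of dppf favours reductive elimination over β-hydride elimination of the alkylpalladium species, and AsPh3 speeds transmetalation. Oxidative addition to the alkenyl iodide is much faster than ionisation of the hindered secondary allylic carbamate at C7, so the carbamate is expected to survive.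

Step 26
Reactants: 43 macrolactam bis-silyl ether
Product: 44 target macrolactam CNP0247621.1
Conditions: HF·pyridine, pyridine, THF, 0 °C → rt
Reagents that add atoms: none
Why: Fluoride-mediated cleavage of silyl ethers: the aryl TIPS group leaves quickly because phenoxide is a good leaving group on silicon, the hindered C11 TBS group more slowly; buffered HF leaves the carbamate, the enamide and the allylic C7–O bond intact.

## Compound list

1 | 3-hydroxy-5-nitrobenzoic acid | O=C(O)c1cc(O)cc([N+](=O)[O-])c1 | starting material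
2 | 3-(hydroxymethyl)-5-nitrophenol | OCc1cc(O)cc([N+](=O)[O-])c1 | intermediate
3 | [3-nitro-5-(triisopropylsilyloxy)phenyl]methanol | OCc1cc(O[Si](C(C)C)(C(C)C)C(C)C)cc([N+](=O)[O-])c1 | intermediate
4 | 3-nitro-5-(triisopropylsilyloxy)benzyl bromide | BrCc1cc(O[Si](C(C)C)(C(C)C)C(C)C)cc([N+](=O)[O-])c1 | intermediate
5 | (S)-4-benzyl-3-propionyloxazolidin-2-one | CCC(=O)N1[C@@H](Cc2ccccc2)COC1=O | starting material
6 | sodium (Z)-enolate of 5 | [Na+].C/C=C(\[O-])N1[C@@H](Cc2ccccc2)COC1=O | intermediate (not isolated)
7 | (S)-4-benzyl-3-[(R)-2-methyl-3-[3-nitro-5-(triisopropylsilyloxy)phenyl]propanoyl]oxazolidin-2-one | O=C([C@H](C)Cc1cc(O[Si](C(C)C)(C(C)C)C(C)C)cc([N+](=O)[O-])c1)N1[C@@H](Cc2ccccc2)COC1=O | intermediate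
8 | (R)-2-methyl-3-[3-nitro-5-(triisopropylsilyloxy)phenyl]propan-1-ol | OC[C@H](C)Cc1cc(O[Si](C(C)C)(C(C)C)C(C)C)cc([N+](=O)[O-])c1 | intermediate
9 | (R)-2-methyl-3-[3-nitro-5-(triisopropylsilyloxy)phenyl]propanal | O=C[C@H](C)Cc1cc(O[Si](C(C)C)(C(C)C)C(C)C)cc([N+](=O)[O-])c1 | intermediate
10 | 2-(diethoxyphosphoryl)acetic acid | CCOP(=O)(CC(=O)O)OCC | starting material
11 | (S)-4-benzyloxazolidin-2-one | O=C1N[C@@H](Cc2ccccc2)CO1 | starting material
12 | mixed pivalic anhydride of 10 | CCOP(=O)(CC(=O)OC(=O)C(C)(C)C)OCC | intermediate (not isolated)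
13 | (S)-4-benzyl-3-[2-(diethoxyphosphoryl)acetyl]oxazolidin-2-one | CCOP(=O)(CC(=O)N1[C@@H](Cc2ccccc2)COC1=O)OCC | intermediate
14 | (S)-4-benzyl-3-[(2E,4R)-4-methyl-5-[3-nitro-5-(triisopropylsilyloxy)phenyl]pent-2-enoyl]oxazolidin-2-one | O=C(/C=C/[C@H](C)Cc1cc(O[Si](C(C)C)(C(C)C)C(C)C)cc([N+](=O)[O-])c1)N1[C@@H](Cc2ccccc2)COC1=O | intermediate
15 | (S)-4-benzyl-3-[(S)-4-methyl-5-[3-nitro-5-(triisopropylsilyloxy)phenyl]pentanoyl]oxazolidin-2-one | O=C(CC[C@H](C)Cc1cc(O[Si](C(C)C)(C(C)C)C(C)C)cc([N+](=O)[O-])c1)N1[C@@H](Cc2ccccc2)COC1=O | intermediate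
16 | sodium (Z)-enolate of 15 | [Na+].[O-]/C(=C\C[C@H](C)Cc1cc(O[Si](C(C)C)(C(C)C)C(C)C)cc([N+](=O)[O-])c1)N1[C@@H](Cc2ccccc2)COC1=O | intermediate (not isolated)
17 | (S)-4-benzyl-3-[(2S,4R)-2-hydroxy-4-methyl-5-[3-nitro-5-(triisopropylsilyloxy)phenyl]pentanoyl]oxazolidin-2-one | O[C@H](C(=O)N1[C@@H](Cc2ccccc2)COC1=O)C[C@H](C)Cc1cc(O[Si](C(C)C)(C(C)C)C(C)C)cc([N+](=O)[O-])c1 | intermediate
18 | (S)-4-benzyl-3-[(2S,4R)-2-methoxy-4-methyl-5-[3-nitro-5-(triisopropylsilyloxy)phenyl]pentanoyl]oxazolidin-2-one | CO[C@H](C(=O)N1[C@@H](Cc2ccccc2)COC1=O)C[C@H](C)Cc1cc(O[Si](C(C)C)(C(C)C)C(C)C)cc([N+](=O)[O-])c1 | intermediate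
19 | (2S,4R)-2-methoxy-4-methyl-5-[3-nitro-5-(triisopropylsilyloxy)phenyl]pentan-1-ol | CO[C@H](CO)C[C@H](C)Cc1cc(O[Si](C(C)C)(C(C)C)C(C)C)cc([N+](=O)[O-])c1 | intermediate
20 | (2S,4R)-2-methoxy-4-methyl-5-[3-nitro-5-(triisopropylsilyloxy)phenyl]pentanal | CO[C@H](C=O)C[C@H](C)Cc1cc(O[Si](C(C)C)(C(C)C)C(C)C)cc([N+](=O)[O-])c1 | intermediate
21 | (R)-4-benzyl-3-propionyloxazolidin-2-one | CCC(=O)N1[C@H](Cc2ccccc2)COC1=O | starting material
22 | dibutylboron (Z)-enolate of 21 | C/C=C(\OB(CCCC)CCCC)N1[C@H](Cc2ccccc2)COC1=O | intermediate (not isolated)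
23 | (R)-4-benzyl-3-[(2R,3R,4S,6R)-3-hydroxy-4-methoxy-2,6-dimethyl-7-[3-nitro-5-(triisopropylsilyloxy)phenyl]heptanoyl]oxazolidin-2-one | O=C([C@H](C)[C@@H](O)[C@@H](OC)C[C@H](C)Cc1cc(O[Si](C(C)C)(C(C)C)C(C)C)cc([N+](=O)[O-])c1)N1[C@H](Cc2ccccc2)COC1=O | intermediate
24 | (R)-4-benzyl-3-[(2R,3R,4S,6R)-3-(tert-butyldimethylsilyloxy)-4-methoxy-2,6-dimethyl-7-[3-nitro-5-(triisopropylsilyloxy)phenyl]heptanoyl]oxazolidin-2-one | O=C([C@H](C)[C@@H](O[Si](C)(C)C(C)(C)C)[C@@H](OC)C[C@H](C)Cc1cc(O[Si](C(C)C)(C(C)C)C(C)C)cc([N+](=O)[O-])c1)N1[C@H](Cc2ccccc2)COC1=O | intermediate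
25 | (2S,3R,4S,6R)-3-(tert-butyldimethylsilyloxy)-4-methoxy-2,6-dimethyl-7-[3-nitro-5-(triisopropylsilyloxy)phenyl]heptan-1-ol | OC[C@H](C)[C@@H](O[Si](C)(C)C(C)(C)C)[C@@H](OC)C[C@H](C)Cc1cc(O[Si](C(C)C)(C(C)C)C(C)C)cc([N+](=O)[O-])c1 | intermediate
26 | (2R,3R,4S,6R)-3-(tert-butyldimethylsilyloxy)-4-methoxy-2,6-dimethyl-7-[3-nitro-5-(triisopropylsilyloxy)phenyl]heptanal | O=C[C@H](C)[C@@H](O[Si](C)(C)C(C)(C)C)[C@@H](OC)C[C@H](C)Cc1cc(O[Si](C(C)C)(C(C)C)C(C)C)cc([N+](=O)[O-])c1 | intermediate
27 | 2-(triphenylphosphoranylidene)propanal | CC(C=O)=P(c1ccccc1)(c1ccccc1)c1ccccc1 | starting material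
28 | (2E,4S,5R,6S,8R)-5-(tert-butyldimethylsilyloxy)-6-methoxy-2,4,8-trimethyl-9-[3-nitro-5-(triisopropylsilyloxy)phenyl]non-2-enal | O=C/C(C)=C/[C@H](C)[C@@H](O[Si](C)(C)C(C)(C)C)[C@@H](OC)C[C@H](C)Cc1cc(O[Si](C(C)C)(C(C)C)C(C)C)cc([N+](=O)[O-])c1 | intermediate
29 | cis-but-2-ene | C/C=C\C | starting material
30 | (Z)-crotylpotassium | [K+].C/C=C\[CH2-] | intermediate (not isolated)
31 | (Z)-crotyldiisopinocampheylborane, isopinocampheyl groups of the (−)-α-pinene series | C/C=C\CB([C@H]1C[C@H]2C[C@@H]([C@@H]1C)C2(C)C)[C@H]1C[C@H]2C[C@@H]([C@@H]1C)C2(C)C | intermediate (not isolated)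
32 | (3S,4R,5E,7S,8R,9S,11R)-8-(tert-butyldimethylsilyloxy)-9-methoxy-3,5,7,11-tetramethyl-12-[3-nitro-5-(triisopropylsilyloxy)phenyl]dodeca-1,5-dien-4-ol | C=C[C@H](C)[C@@H](O)/C(C)=C/[C@H](C)[C@@H](O[Si](C)(C)C(C)(C)C)[C@@H](OC)C[C@H](C)Cc1cc(O[Si](C(C)C)(C(C)C)C(C)C)cc([N+](=O)[O-])c1 | intermediate
33 | N-(trichloroacetyl)carbamate of 32 | C=C[C@H](C)[C@@H](OC(=O)NC(=O)C(Cl)(Cl)Cl)/C(C)=C/[C@H](C)[C@@H](O[Si](C)(C)C(C)(C)C)[C@@H](OC)C[C@H](C)Cc1cc(O[Si](C(C)C)(C(C)C)C(C)C)cc([N+](=O)[O-])c1 | intermediate (not isolated)
34 | carbamate of 32 (nitroarene), (3S,4R,5E,7S,8R,9S,11R) | C=C[C@H](C)[C@@H](OC(N)=O)/C(C)=C/[C@H](C)[C@@H](O[Si](C)(C)C(C)(C)C)[C@@H](OC)C[C@H](C)Cc1cc(O[Si](C(C)C)(C(C)C)C(C)C)cc([N+](=O)[O-])c1 | intermediate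
35 | aniline corresponding to 34 | C=C[C@H](C)[C@@H](OC(N)=O)/C(C)=C/[C@H](C)[C@@H](O[Si](C)(C)C(C)(C)C)[C@@H](OC)C[C@H](C)Cc1cc(O[Si](C(C)C)(C(C)C)C(C)C)cc(N)c1 | intermediate
36 | diethyl methylmalonate | CCOC(=O)C(C)C(=O)OCC | starting material
37 | sodium enolate of 36 | [Na+].CCOC(=O)[C-](C)C(=O)OCC | intermediate (not isolated)
38 | diethyl 2-(diiodomethyl)-2-methylmalonate | CCOC(=O)C(C)(C(I)I)C(=O)OCC | intermediate
39 | (E)-3-iodo-2-methylacrylic acid | I/C=C(\C)C(=O)O | intermediate
40 | (E)-3-iodo-2-methylacryloyl chloride | I/C=C(\C)C(Cl)=O | intermediate (not isolated)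
41 | seco (E)-3-iodo-2-methylacrylanilide with C6 vinyl group, C7 carbamate, C11 O-TBS, phenol O-TIPS; (6S,7R,10S,11R,12S,14R) | I/C=C(\C)C(=O)Nc1cc(O[Si](C(C)C)(C(C)C)C(C)C)cc(c1)C[C@@H](C)C[C@H](OC)[C@H](O[Si](C)(C)C(C)(C)C)[C@@H](C)/C=C(\C)[C@H](OC(N)=O)[C@@H](C)C=C | intermediate
42 | C4 B-alkyl-9-borabicyclo[3.3.1]nonane from 41 | I/C=C(\C)C(=O)Nc1cc(O[Si](C(C)C)(C(C)C)C(C)C)cc(c1)C[C@@H](C)C[C@H](OC)[C@H](O[Si](C)(C)C(C)(C)C)[C@@H](C)/C=C(\C)[C@H](OC(N)=O)[C@@H](C)CCB1C2CCCC1CCC2 | intermediate (not isolated)
43 | macrolactam with C11 O-TBS and phenol O-TIPS | CO[C@H]1C[C@H](C)Cc2cc(O[Si](C(C)C)(C(C)C)C(C)C)cc(c2)NC(=O)/C(C)=C/CC[C@H](C)[C@@H](OC(N)=O)/C(C)=C/[C@H](C)[C@H]1O[Si](C)(C)C(C)(C)C | intermediate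
44 | CNP0247621.1 | CO[C@H]1C[C@H](C)Cc2cc(O)cc(c2)NC(=O)/C(C)=C/CC[C@H](C)[C@@H](OC(N)=O)/C(C)=C/[C@H](C)[C@H]1O | target

## Step count and least certain steps

Total: 26 steps (23 on the main line from 1, one for phosphonate 13, two for acid 39). Longest linear sequence: 23 steps (steps 1–6, 8–21 and 24–26).

**Step 25 (key step).** The most likely failure is coupling between molecules (oligomerisation) outrunning ring closure, because the 19-membered transition state has little pre-organisation. Protodeboronation or β-hydride elimination of the alkylpalladium intermediate, and incomplete hydroboration if N–H bonds consume the borane, are the other ways to lose material. Loss of the aryl silyl group under aqueous carbonate would be harmless, since it is removed in step 26 anyway. The fallback keeps the C3–C4 coupling of the crotylation vinyl group but runs it between two molecules and closes the ring at the amide. It sets out from carbamate 34 and acid 39 and returns at 43. Acid 39 is esterified (allyl bromide, K2CO3, DMF) to allyl (E)-3-iodo-2-methylacrylate F1. Carbamate 34 is hydroborated with 9-BBN to the C4 B-alkyl-9-borabicyclononane F2, which is coupled with F1 (Pd(dppf)Cl2, AsPh3, Cs2CO3, DMF/THF/H2O) to the nitro allyl ester F3. Reduction with Fe/NH4Cl gives the amino allyl ester F4, Pd(PPh3)4 with morpholine frees the seco amino acid F5, and macrolactamisation (BOP-Cl, iPr2NEt, toluene, high dilution) gives 43.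

**Step 19.** The crotyl transfer to enal 28 gets no help from the substrate, so incomplete facial control by the reagent, or erosion of the syn selectivity if the borane warms and isomerises before it reacts, would give stereoisomers at C6/C7. Partial loss of the aryl silyl ether in the perborate work-up is a further way to lose material. The fallback sets the C6/C7 pair by an auxiliary aldol and builds the vinyl group afterwards; it sets out from enal 28 and imide 21 and returns at 32. The boron enolate of 21 (Bu2BOTf, iPr2NEt, CH2Cl2, −78 → 0 °C) adds to 28 to give the syn aldol adduct (R)-4-benzyl-3-[(2R,3R,4E,6S,7R,8S,10R)-7-(tert-butyldimethylsilyloxy)-3-hydroxy-8-methoxy-2,4,6,10-tetramethyl-11-[3-nitro-5-(triisopropylsilyloxy)phenyl]undec-4-enoyl]oxazolidin-2-one F6. TESOTf and 2,6-lutidine give the C7 triethylsilyl ether of the aldol adduct F7, LiBH4 gives the primary alcohol F8, Dess–Martin oxidation gives the aldehyde F9, and methylenation with Ph3P=CH2 (from Ph3PCH3Br and KN(SiMe3)2, THF, −78 → 0 °C) gives the C7 triethylsilyl ether of 32 F10. PPTS in MeOH at 0 °C removes only the triethylsilyl group and gives 32.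

**Step 14.** The α-methoxy aldehyde 20 may hydrate or epimerise at C12 under the amine and the boron Lewis acid before it is consumed, and the hindered aldolate may revert during the oxidative work-up. The fallback replaces the auxiliary aldol and the Wittig homologation by a substrate-controlled crotylation and a cross-metathesis; it sets out from 20 and returns at 28, bypassing steps 14 to 18. Purchased (Z)-crotylboronic acid pinacol ester adds to 20 (toluene, rt; triethanolamine work-up) through a chair transition state; a (Z)-crotylboronate adds to an α-alkoxy aldehyde with a strong 10,11-syn, 11,12-anti preference, which should give (3S,4R,5S,7R)-5-methoxy-3,7-dimethyl-8-[3-nitro-5-(triisopropylsilyloxy)phenyl]oct-1-en-4-ol F11. Silylation (TBSOTf, 2,6-lutidine) gives its TBS ether F12, and cross-metathesis with an excess of methacrolein (second-generation Hoveyda–Grubbs catalyst RuCl2(H2IMes)(=CH-C6H4-2-OiPr), CH2Cl2, 40 °C) gives the E enal 28.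

**Step 9.** Hydrogenation may be slow on the conjugated alkene, and prolonged exposure risks partial reduction of the nitro group or catalyst deactivation by it. The fallback avoids the alkene altogether; it sets out from alcohol 8 and returns at 15. Iodination (I2, PPh3, imidazole) gives (R)-1-(3-iodo-2-methylpropyl)-3-nitro-5-(triisopropylsilyloxy)benzene F13. Alkylation of di-tert-butyl malonate (NaH, DMF) gives di-tert-butyl 2-[(S)-2-methyl-3-[3-nitro-5-(triisopropylsilyloxy)phenyl]propyl]malonate F14. Ester cleavage and decarboxylation (TFA, CH2Cl2; then toluene, 110 °C) give (S)-4-methyl-5-[3-nitro-5-(triisopropylsilyloxy)phenyl]pentanoic acid F15, which is attached to auxiliary 11 (PivCl, Et3N; then 11, LiCl) to give 15.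

## Further compounds

F1 | step 25 | allyl (E)-3-iodo-2-methylacrylate | I/C=C(\C)C(=O)OCC=C
F2 | step 25 | C4 B-alkyl-9-borabicyclo[3.3.1]nonane from 34 | B1(C2CCCC1CCC2)CC[C@H](C)[C@@H](OC(N)=O)/C(C)=C/[C@H](C)[C@@H](O[Si](C)(C)C(C)(C)C)[C@@H](OC)C[C@H](C)Cc1cc(O[Si](C(C)C)(C(C)C)C(C)C)cc([N+](=O)[O-])c1
F3 | step 25 | nitro allyl ester: C1 allyl ester of the open chain with C2=C3 in place | C=CCOC(=O)/C(C)=C/CC[C@H](C)[C@@H](OC(N)=O)/C(C)=C/[C@H](C)[C@@H](O[Si](C)(C)C(C)(C)C)[C@@H](OC)C[C@H](C)Cc1cc(O[Si](C(C)C)(C(C)C)C(C)C)cc([N+](=O)[O-])c1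
F4 | step 25 | amino allyl ester | C=CCOC(=O)/C(C)=C/CC[C@H](C)[C@@H](OC(N)=O)/C(C)=C/[C@H](C)[C@@H](O[Si](C)(C)C(C)(C)C)[C@@H](OC)C[C@H](C)Cc1cc(O[Si](C(C)C)(C(C)C)C(C)C)cc(N)c1
F5 | step 25 | seco amino acid | OC(=O)/C(C)=C/CC[C@H](C)[C@@H](OC(N)=O)/C(C)=C/[C@H](C)[C@@H](O[Si](C)(C)C(C)(C)C)[C@@H](OC)C[C@H](C)Cc1cc(O[Si](C(C)C)(C(C)C)C(C)C)cc(N)c1
F6 | step 19 | (R)-4-benzyl-3-[(2R,3R,4E,6S,7R,8S,10R)-7-(tert-butyldimethylsilyloxy)-3-hydroxy-8-methoxy-2,4,6,10-tetramethyl-11-[3-nitro-5-(triisopropylsilyloxy)phenyl]undec-4-enoyl]oxazolidin-2-one | O=C([C@H](C)[C@@H](O)/C(C)=C/[C@H](C)[C@@H](O[Si](C)(C)C(C)(C)C)[C@@H](OC)C[C@H](C)Cc1cc(O[Si](C(C)C)(C(C)C)C(C)C)cc([N+](=O)[O-])c1)N1[C@H](Cc2ccccc2)COC1=O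
F7 | step 19 | C7 triethylsilyl ether of F6 | O=C([C@H](C)[C@@H](O[Si](CC)(CC)CC)/C(C)=C/[C@H](C)[C@@H](O[Si](C)(C)C(C)(C)C)[C@@H](OC)C[C@H](C)Cc1cc(O[Si](C(C)C)(C(C)C)C(C)C)cc([N+](=O)[O-])c1)N1[C@H](Cc2ccccc2)COC1=O
F8 | step 19 | (2S,3R,4E,6S,7R,8S,10R)-7-(tert-butyldimethylsilyloxy)-8-methoxy-2,4,6,10-tetramethyl-11-[3-nitro-5-(triisopropylsilyloxy)phenyl]-3-(triethylsilyloxy)undec-4-en-1-ol | OC[C@H](C)[C@@H](O[Si](CC)(CC)CC)/C(C)=C/[C@H](C)[C@@H](O[Si](C)(C)C(C)(C)C)[C@@H](OC)C[C@H](C)Cc1cc(O[Si](C(C)C)(C(C)C)C(C)C)cc([N+](=O)[O-])c1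
F9 | step 19 | (2R,3R,4E,6S,7R,8S,10R)-7-(tert-butyldimethylsilyloxy)-8-methoxy-2,4,6,10-tetramethyl-11-[3-nitro-5-(triisopropylsilyloxy)phenyl]-3-(triethylsilyloxy)undec-4-enal | O=C[C@H](C)[C@@H](O[Si](CC)(CC)CC)/C(C)=C/[C@H](C)[C@@H](O[Si](C)(C)C(C)(C)C)[C@@H](OC)C[C@H](C)Cc1cc(O[Si](C(C)C)(C(C)C)C(C)C)cc([N+](=O)[O-])c1
F10 | step 19 | C7 triethylsilyl ether of 32 | C=C[C@H](C)[C@@H](O[Si](CC)(CC)CC)/C(C)=C/[C@H](C)[C@@H](O[Si](C)(C)C(C)(C)C)[C@@H](OC)C[C@H](C)Cc1cc(O[Si](C(C)C)(C(C)C)C(C)C)cc([N+](=O)[O-])c1
F11 | step 14 | (3S,4R,5S,7R)-5-methoxy-3,7-dimethyl-8-[3-nitro-5-(triisopropylsilyloxy)phenyl]oct-1-en-4-ol | C=C[C@H](C)[C@@H](O)[C@@H](OC)C[C@H](C)Cc1cc(O[Si](C(C)C)(C(C)C)C(C)C)cc([N+](=O)[O-])c1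
F12 | step 14 | TBS ether of F11 | C=C[C@H](C)[C@@H](O[Si](C)(C)C(C)(C)C)[C@@H](OC)C[C@H](C)Cc1cc(O[Si](C(C)C)(C(C)C)C(C)C)cc([N+](=O)[O-])c1
F13 | step 9 | (R)-1-(3-iodo-2-methylpropyl)-3-nitro-5-(triisopropylsilyloxy)benzene | IC[C@H](C)Cc1cc(O[Si](C(C)C)(C(C)C)C(C)C)cc([N+](=O)[O-])c1
F14 | step 9 | di-tert-butyl 2-[(S)-2-methyl-3-[3-nitro-5-(triisopropylsilyloxy)phenyl]propyl]malonate | CC(C)(C)OC(=O)C(C[C@H](C)Cc1cc(O[Si](C(C)C)(C(C)C)C(C)C)cc([N+](=O)[O-])c1)C(=O)OC(C)(C)C
F15 | step 9 | (S)-4-methyl-5-[3-nitro-5-(triisopropylsilyloxy)phenyl]pentanoic acid | OC(=O)CC[C@H](C)Cc1cc(O[Si](C(C)C)(C(C)C)C(C)C)cc([N+](=O)[O-])c1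
A1 | alternative 1 | N-(4-methoxybenzyl) macrolactam with free phenol, C7 O-TES and C11 O-TBS | CO[C@H]1C[C@H](C)Cc2cc(O)cc(c2)N(Cc3ccc(OC)cc3)C(=O)/C(C)=C/CC[C@H](C)[C@@H](O[Si](CC)(CC)CC)/C(C)=C/[C@H](C)[C@H]1O[Si](C)(C)C(C)(C)C
A2 | alternative 2 | macrocyclic C8≡C9 alkyne with C7 O-TES, C11 O-TBS and phenol O-TBS | CO[C@H]1C[C@H](C)Cc2cc(O[Si](C)(C)C(C)(C)C)cc(c2)NC(=O)/C(C)=C/CC[C@H](C)[C@@H](O[Si](CC)(CC)CC)C#C[C@H](C)[C@H]1O[Si](C)(C)C(C)(C)C
A3 | alternative 3 | macrolactam with C7 O-TES, C11 O-TBS and phenol O-TIPS | CO[C@H]1C[C@H](C)Cc2cc(O[Si](C(C)C)(C(C)C)C(C)C)cc(c2)NC(=O)/C(C)=C/CC[C@H](C)[C@@H](O[Si](CC)(CC)CC)/C(C)=C/[C@H](C)[C@H]1O[Si](C)(C)C(C)(C)C
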